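# Proposed synthesis of CNP0203887.1 by enone–cyclobutene photocycloaddition and thermal ring expansion

## Analysis of the target

Numbering used throughout: the ring is C1–C10 (C1, C2 = CH2; C3 = ketone; C4 = methyl carbinol; C5 = isobutyrate carbon; C6 = lactone O–CH; C7 = ring-fusion CH; C8 = free carbinol; C9 = isovalerate carbon; C10 = CH–CH3). The lactone carbons are C11 (bearing the C13 methylene) and C12 (carbonyl).

- The target is a germacranolide: a ten-membered carbocycle with an α-methylene-γ-butyrolactone trans-fused across C6 (oxygen) and C7 (C11).
- Seven contiguous stereocentres, C4 to C10, line one side of the ring (4R,5R,6S,7R,8R,9R,10R); only C1, C2 and C3 carry none.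
- Drawn as a zigzag, the oxygens on C5, C6, C8 and C9 and the C7–C11 bond lie on one side; the tertiary C4 hydroxyl and the C10 methyl lie on the other.
- The oxygens are differentiated pairwise: C4–OH is free beside the C5 isobutyrate, C8–OH is free beside the C9 isovalerate, and the lactone closes on O6 and not on O8.
- Sensitive groups are the methylene lactone (Michael acceptor), the tertiary α-ketol at C3/C4, and two esters next to free hydroxyls (acyl shift, translactonisation).
- The difficulty is a medium ring on which stereocontrol must be exerted seven times, with late differentiation of four oxygens.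
- The plan rests on two observations. First, C3(=O), C4(CH3), C9, C10(CH3), C1 and C2 are the six carbons of 2,4-dimethylcyclohex-2-enone. Second, the dioxygen pairs C4/C5 and C8/C9 are the two alkenes of a cyclodeca-4,8-dien-3-one, which is that enone with the four cyclobutene carbons C5–C8 inserted into its C4=C9 bond.

## Retrosynthetic reasoning

**C9–O (27 to 26).** The isovalerate C–O bond at C9 is cut last, back to the cis-epoxide 26. Opening of the epoxide at C9 by the acid installs the ester and frees the C8 hydroxyl in the same event, so the two oxygens never have to be told apart by protection. The forward step must attack C9, not C8, with inversion.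

**C8/C9 oxygen, C3 carbonyl, C5 ester (26 to 22).** The epoxide goes back to the Z alkene of 25, the C3 ketone to the silyl-protected carbinol of 23 via 24, and the C5 isobutyrate to diol 22. C3 is kept at the carbinol level through the middle of the route for two reasons: a C3 carbonyl would prevent acid-mediated opening at the neighbouring tertiary C4, and it would not survive the hydride step needed at C11.

**Lactone (22 to 21).** The bonds O6–C12 and C11–C12 are cut. This leaves the homopropargylic alcohol 21, with C12 returning by carbonylation. The method makes the methylene lactone in one neutral step and needs no enolate chemistry on a finished lactone.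

**C4–O and C5–O (21 to 19).** The (4E) alkene cannot give the 4R,5R pair by syn addition. The C4–O bond is therefore cut back to epoxide 20 (hydrolytic opening at the tertiary carbon with inversion), and 20 to allylic alcohol 19, whose free C6 hydroxyl directs the oxidant and singles out C4=C5 from C8=C9.

**C11≡C13 (19 to 14).** The alkyne is taken back through aldehyde 17 to the C7 methyl ester of 14; C13 comes from a diazomethane reagent. Silyl ethers 16 and 18 and diol 15 only serve to keep O6 protected and non-leaving while C11 is an aldehyde.

**C3 carbinol (14 to 12).** Silyl ether 14 and carbinol 13 return to dienone 12.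

**Ring (12 to 11).** Reconnecting C4–C9 and C5–C8 folds the ten-membered dienone into tricycle 11, a bicyclo[2.2.0]hexane fused to a cyclohexanone. No macrocyclisation is needed; the forward step only has to release strain without letting the 1,5-diene rearrange.

**Key disconnection (11 to 5 and 10).** Cutting C4–C5 and C8–C9 gives enone 5 and cyclobutene 10. 5 carries the ketone and both methyl groups (C10 stereocentre); 10 carries C6 and C7 with their trans relationship. The forward step must join C4 to C5 (not to C8) and add anti to the C10 methyl.

**Building blocks.** 5 is reached from 1 by exchanging the isopropylidene carbon for the ketone and the old carbonyl carbon for the methyl-bearing alkene carbon. 10 is reached from 6 through photoisomer 7, whose β-lactone is opened with inversion (8) and resolved (9).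

## Alternatives that were turned down

**Alternative 1: anionic oxy-Cope ring expansion.**
- Disconnection: C1–C10 is cut and C3–C8 reconnected, so the ring becomes a cyclohexanol with a vinyl group on the carbinol carbon and a (Z)-propenyl group next to it.
- Forward key step: a potassium alkoxide undergoes a charge-accelerated [3,3] shift to A1, an (E)-cyclodec-8-en-3-one that keeps C4–C7 from the six-membered ring and sets C10 in the chair transition state.
- For: the rearrangement is well tried for ten-membered ketones and runs at low temperature. The ketone appears at C3 directly. The C8=C9 bond of A1 is E, the geometry that plain syn-dihydroxylation turns into the 8,9-diol of the target. On precedent and on the C8/C9 pair this plan is stronger than the chosen one.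
- Against: the precursor of A1 needs four contiguous substituted centres and two specific alkenyl groups on one cyclohexane, a long linear sequence. The alkoxide sits next to an oxygenated carbon, so fragmentation and elimination channels exist. C10 depends on chair versus boat and on the Z purity of the propenyl group. The isopropenyl group at C7 must still be oxidised at a methyl group late.
- Comparison: the chosen route offers two small building blocks made in three and four steps and both ring alkenes in one operation; it pays with an unproven orientation and a Z alkene at C8=C9.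

**Alternative 2: carbonylative Stille macrocyclisation.**
- Disconnection: C2–C3 and C3–C4 are cut, leaving an open chain with a (Z)-alkenylstannane and an (E)-alkenyl iodide; C3 returns as CO.
- Forward key step: palladium-catalysed carbonylative coupling closes the ring to the cross-conjugated dienone A2.
- For: all centres C6–C10 are set on an open chain or a five-membered ring, where control is dependable. C8 (silyl ether) and C9 (isovalerate) are already distinguished in A2, which is better than in the chosen route, where that distinction rests on the last step.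
- Against: a strained ten-membered ring must close under high dilution while CO insertion outruns direct coupling to the nine-membered ring. A2 then needs selective saturation of C1=C2 beside a second enone. Its (E)-C4=C5 enone meets the same problem at C4 as the chosen route, but with the ketone already in place, where opening at C4 is blocked. The lactone must be oxidised up at the end.
- Comparison: the chosen route avoids macrocyclisation and is much shorter to the ring.

**Alternative 3: Grob fragmentation.**
- Disconnection: C4–C9 is reconnected, giving a trans-decalin with an alkoxide at C9 and a sulfonate at C5.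
- Forward key step: base-induced fragmentation gives A3, an (E)-cyclodec-4-en-9-one with C3 as a ketal.
- For: the fragmentation is stereospecific and among the most reliable routes to medium rings. C3 and C9 arrive as distinct, masked carbonyls and C8 is already protected. On certainty of ring formation and on differentiation of oxygens it is stronger than the chosen plan.
- Against: C10 lies α to the new C9 ketone of A3 and can epimerise under the alkoxide base. The C9 ketone must then be reduced with the right facial sense on a medium ring. The decalin precursor, with six centres and a fused methylene-tetrahydrofuran, is a long linear synthesis. The (E)-C4=C5 alkene still needs the same epoxidation–inversion sequence used here.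
- Comparison: the chosen route breaks the same C4–C9 bond but builds its precursor in a single photochemical step.

Key step: step 8

## Route

Remarks on the chemistry (assumptions):
- The carbinol carbons created in steps 1 and 10 (C1 of 2, C2 of 3 and 4, C3 of 13–24) are transient. Either epimer serves, so they are written without configuration.
- In step 6 it cannot be predicted which enantiomer of 1-phenylethylamine gives the less soluble salt with the (1R,4R) acid; a trial crystallisation settles the choice.
- The geometry of 12 is taken as (4E,8Z), as derived in step 9. The later steps are built on it.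

Step 1
Reactants: 1 (R)-(+)-pulegone
Product: 2 (5R)-1,5-dimethyl-2-(propan-2-ylidene)cyclohexan-1-ol
Conditions: CH3Li, CeCl3, THF, −78 °C
Reagents that add atoms: methyllithium, C[Li]
Why: 1,2-addition of the organocerium reagent to a hindered, enolisable enone; cerium suppresses enolisation and conjugate addition. The new carbinol centre becomes sp2 in step 3, so its configuration does not matter.

Step 2
Reactants: 2 (5R)-1,5-dimethyl-2-(propan-2-ylidene)cyclohexan-1-ol
Product: 3 (4R)-2-hydroxy-2,4-dimethylcyclohexan-1-one
Conditions: O3, CH2Cl2/CH3OH, −78 °C; (CH3)2S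
Reagents that add atoms: ozone, [O-][O+]=O
Why: Ozonolysis with reductive work-up (Criegee mechanism) removes the isopropylidene carbon as acetone and leaves the ring carbon as a ketone beside the tertiary carbinol; the methyl-bearing stereocentre is remote.

Step 3
Reactants: 3 (4R)-2-hydroxy-2,4-dimethylcyclohexan-1-one
Product: 5 (R)-2,4-dimethylcyclohex-2-en-1-one, via chlorosulfite ester 4 (not isolated)
Conditions: SOCl2, pyridine, CH2Cl2, −10 to 20 °C
Reagents that add atoms: none
Why: Dehydration of a tertiary alcohol through its chlorosulfite (E2 with pyridine); with the C2 methyl equatorial the leaving group is axial and anti-periplanar to the axial ring hydrogen at C3, which leads to the conjugated endocyclic enone. The stereocentre is not involved.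

Step 4
Reactants: 6 2H-pyran-2-one
Product: 7 rac-2-oxabicyclo[2.2.0]hex-5-en-3-one
Conditions: hν (300 nm), Et2O, −10 °C
Reagents that add atoms: none
Why: Photochemical disrotatory 4π electrocyclisation of the pyranone diene, a known valence isomerisation; the bicyclic β-lactone is racemic and is kept cold.

Step 5
Reactants: 7 rac-2-oxabicyclo[2.2.0]hex-5-en-3-one
Product: 8 rac-trans-4-(2,2-dimethylpropanoyloxy)cyclobut-2-ene-1-carboxylic acid
Conditions: CsO2CC(CH3)3 (3 equiv), (CH3)3CCO2H, DMF, 0 °C; cold 1 M HCl
Reagents that add atoms: cesium pivalate, CC(C)(C)C(=O)[O-].[Cs+]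
Why: Alkyl–oxygen cleavage of a strained allylic β-lactone by a carboxylate (SN2 at the carbon bearing the ring oxygen, as in carboxylate openings of β-lactones) inverts that carbon and places the new ester trans to the carboxyl group. An acyloxy group is used at this carbon because an ether or silyl ether donor would make the trans-disubstituted cyclobutene open conrotatorily near room temperature.

Step 6
Reactants: 8 rac-trans-4-(2,2-dimethylpropanoyloxy)cyclobut-2-ene-1-carboxylic acid
Product: 9 (1R,4R)-4-(2,2-dimethylpropanoyloxy)cyclobut-2-ene-1-carboxylic acid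
Conditions: 1-phenylethylamine (0.55 equiv, the enantiomer that delivers the 1R,4R acid), EtOAc/pentane, −20 °C, two crystallisations; 1 M KHSO4/Et2O, 0 °C
Reagents that add atoms: none
Why: Classical resolution by crystallisation of diastereomeric ammonium salts, run without heating because the cyclobutene is thermally labile; this fixes C6 and C7 of the target.

Step 7
Reactants: 9 (1R,4R)-4-(2,2-dimethylpropanoyloxy)cyclobut-2-ene-1-carboxylic acid
Product: 10 methyl (1R,4R)-4-(2,2-dimethylpropanoyloxy)cyclobut-2-ene-1-carboxylate
Conditions: (CH3)3SiCHN2, PhCH3/CH3OH, 0 °C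
Reagents that add atoms: (trimethylsilyl)diazomethane, C[Si](C)(C)C=[N+]=[N-]
Why: Esterification with a diazomethane equivalent under neutral conditions at 0 °C, which avoids base (epimerisation α to the carboxyl) and heat.

Step 8
Reactants: 5 (R)-2,4-dimethylcyclohex-2-en-1-one; 10 methyl (1R,4R)-4-(2,2-dimethylpropanoyloxy)cyclobut-2-ene-1-carboxylate
Product: 11 cis-anti-cis tricyclic photoadduct (C3 ketone, C4 methyl, exo C6 pivalate, endo C7 CO2CH3, C10 methyl)
Conditions: hν (350 nm, Pyrex), CH2Cl2, −30 °C, 5 (1.5 equiv) added in portions
Reagents that add atoms: none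
Why: Proposed new method: the enone triplet (n→π* excitation, intersystem crossing) adds stepwise to the strained cis double bond of 10 through a 1,4-diradical, and the central four-membered ring C4–C5–C8–C9 closes by radical recombination after spin inversion, a formal [2π+2π] closure that gives cis six–four and cis four–four fusions with the two outer rings anti. The closest known reaction type is the [2+2] photocycloaddition of cyclohexenones to cyclobutenes and cyclobutene esters, which gives cis-anti-cis tricyclo[4.4.0.0(2,5)]decanones; what has not been shown is control of orientation by two different substituents on the sp3 carbons of the cyclobutene. C9 is set by attack on the enone face opposite the C10 methyl, C4 by the obligatory cis fusion of the six- and four-membered rings, and C5 and C8 by the cyclobutene face that is attacked. The step needs C4 to bond to C5 and not to C8; because the C4 methyl of a cis-anti-cis adduct points into the fold of the bicyclo[2.2.0]hexane, the substituent on the sp3 carbon next to the C4-bound carbon has to be exo, so orientation and facial choice are coupled: attack anti to the pivalate gives 11, attack anti to the methyl ester gives the regioisomer. Only the bulk of the pivalate over its face of the four-membered ring, against the flat methyl ester on the other face, biases this choice, so a modest preference at best is expected and the regioisomer is removed by chromatography. With the (1R,4R) cyclobutene the anti-to-methyl, anti-to-pivalate and cis-anti-cis preferences all lead to the same adduct (matched pair); C6, C7 and C10 are not touched. Irradiation through Pyrex at −30 °C excites only the enone and keeps 10 from ring opening, and portionwise addition of 5 limits enone dimerisation.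

Step 9
Reactants: 11 cis-anti-cis tricyclic photoadduct
Product: 12 (4E,8Z)-4,10-dimethylcyclodeca-4,8-dien-3-one with C6 pivalate and C7 CO2CH3
Conditions: PhCH3 (0.02 M), steel flow coil, 300 °C, 100 bar, residence a few seconds, immediate cooling
Reagents that add atoms: none
Why: Thermal cycloreversion of the bicyclo[2.2.0]hexane, known for cis-anti-cis tricyclo[4.4.0.0(2,5)]decanones: the shared C5–C8 bond breaks to a cyclohexane-1,4-diyl, which then cleaves the ketone-activated C4–C9 bond. In the chair diyl with the C6 and C7 substituents equatorial, C3 is equatorial on C4 (giving 4E) and C10 is axial on C9 (giving 8Z). C6, C7 and C10 are untouched, and the short contact time limits Cope rearrangement of the 1,5-diene.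

Step 10
Reactants: 12 (4E,8Z)-dienone
Product: 13 C3 allylic alcohol of 12
Conditions: NaBH4, CeCl3·7H2O, CH3OH, −78 °C
Reagents that add atoms: none
Why: Luche 1,2-reduction of the enone; the esters are not reduced at −78 °C. The new C3 centre is removed again in step 22, so its configuration is immaterial.

Step 11
Reactants: 13 C3 allylic alcohol
Product: 14 C3 tert-butyldimethylsilyl ether
Conditions: t-BuMe2SiOTf, 2,6-lutidine, CH2Cl2, −78 °C
Reagents that add atoms: tert-butyldimethylsilyl triflate, CC(C)(C)[Si](C)(C)OS(=O)(=O)C(F)(F)F
Why: Silylation of a hindered allylic alcohol with the silyl triflate; the hindered pyridine base does not provoke elimination of the β-acyloxy ester.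

Step 12
Reactants: 14 C3 silyl ether
Product: 15 diol with C6 OH and C7 CH2OH
Conditions: i-Bu2AlH (6 equiv), CH2Cl2, −78 to −20 °C; aq. KNaC4H4O6
Reagents that add atoms: none
Why: The aluminium hydride reduces the methyl ester to the primary alcohol and cleaves the pivalate in the same operation. Under these non-basic conditions C7 is not epimerised, and the covalent aluminium alkoxide at C6 does not trigger an oxy-Cope shift.

Step 13
Reactants: 15 diol
Product: 16 bis(triethylsilyl) ether
Conditions: Et3SiOTf, 2,6-lutidine, CH2Cl2, −78 °C
Reagents that add atoms: triethylsilyl triflate, CC[Si](CC)(CC)OS(=O)(=O)C(F)(F)F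
Why: Exhaustive silylation; triethylsilyl is chosen because the primary ether can be oxidised directly and the secondary one is later cleaved without loss of the C3 tert-butyldimethylsilyl ether.

Step 14
Reactants: 16 bis(triethylsilyl) ether
Product: 17 C7 aldehyde with C6 OSiEt3
Conditions: (COCl)2, DMSO, CH2Cl2, −78 to −40 °C; Et3N, −78 °C
Reagents that add atoms: none
Why: Swern conditions convert a primary triethylsilyl ether directly into the aldehyde while secondary silyl ethers remain (known chemoselective oxidative desilylation). The β,γ-unsaturated aldehyde is kept cold and used at once so that C8=C9 does not move into conjugation.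

Step 15
Reactants: 17 C7 aldehyde
Product: 18 C7 ethynyl compound
Conditions: (CH3)3SiCHN2, LiN(i-Pr)2, THF, −78 to 0 °C
Reagents that add atoms: (trimethylsilyl)diazomethane, C[Si](C)(C)C=[N+]=[N-]
Why: Colvin rearrangement: the lithiated diazo compound adds to the aldehyde, Peterson elimination gives a diazoalkene, and the alkylidene carbene undergoes a 1,2-hydrogen shift to the terminal alkyne. Addition at −78 °C outruns enolisation, so C7 keeps its configuration; O6 is silylated, so there is no alkoxide in the 1,5-diene.

Step 16
Reactants: 18 C7 ethynyl compound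
Product: 19 C6 alcohol
Conditions: pyridinium p-toluenesulfonate, CH3OH/CH2Cl2, 0 °C
Reagents that add atoms: none
Why: Acid-catalysed methanolysis removes the secondary triethylsilyl ether selectively in the presence of the bulkier tert-butyldimethylsilyl ether.

Step 17
Reactants: 19 C6 alcohol
Product: 20 4,5-epoxy alcohol (oxygen syn to the C6 hydroxyl)
Conditions: VO(acac)2 (5 mol%), t-BuOOH, CH2Cl2, 0 °C
Reagents that add atoms: tert-butyl hydroperoxide, CC(C)(C)OO
Why: Vanadium-catalysed, hydroxyl-directed epoxidation reaches only the allylic C4=C5 bond; C8=C9 is homoallylic and slower. Because the C4 methyl is cis to C6, A(1,3) strain holds H6 in the alkene plane, so oxygen is delivered on the face of the C6 hydroxyl, which is also the outer face of the E alkene (threo epoxy alcohol). This sets C5–O as in the target and C4–O with the opposite sense, as required for step 18.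

Step 18
Reactants: 20 4,5-epoxy alcohol
Product: 21 (4R,5R)-4,5,6-triol
Conditions: HClO4 (cat.), THF/H2O, 0 °C
Reagents that add atoms: water, O
Why: Acid-catalysed hydrolysis of a trisubstituted epoxide: water attacks the tertiary C4 with inversion while the C5–O bond is retained, which gives the 4R,5R pair. The alkyne, the Z alkene and the silyl ether tolerate dilute acid at 0 °C.

Step 19
Reactants: 21 4,5,6-triol
Product: 22 trans-fused α-methylene lactone 4,5-diol
Conditions: PdCl2 (5 mol%), PPh3, SnCl2, CO (8 bar), CH3CN, 75 °C
Reagents that add atoms: carbon monoxide, [C-]#[O+]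
Why: Palladium-catalysed cyclocarbonylation of a homopropargylic alcohol: an alkoxycarbonyl–palladium species (divalent palladium) formed at O6 adds cis across the alkyne and protonolysis releases the α-methylene-γ-butyrolactone. The five-membered ring from O6 should form in preference to a six-membered ring from the more hindered O5, and the trans fusion follows from the C6/C7 configuration.

Step 20
Reactants: 22 α-methylene lactone 4,5-diol
Product: 23 C5 isobutyrate
Conditions: (i-PrCO)2O, 4-(dimethylamino)pyridine, Et3N, CH2Cl2, 25 °C
Reagents that add atoms: isobutyric anhydride, CC(C)C(=O)OC(=O)C(C)C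
Why: Nucleophile-catalysed acylation of the only secondary hydroxyl; the tertiary C4 hydroxyl is inert under these conditions and C3 is still protected.

Step 21
Reactants: 23 C5 isobutyrate
Product: 24 C3 alcohol
Conditions: HF·pyridine, pyridine, THF, 0 to 25 °C
Reagents that add atoms: none
Why: Fluoride-mediated cleavage of the silyl ether under buffered, weakly acidic conditions that leave the methylene lactone and the ester alone and do not promote acyl migration.

Step 22
Reactants: 24 C3 alcohol
Product: 25 C3 ketone with 8Z alkene
Conditions: Dess–Martin periodinane, NaHCO3, CH2Cl2, 0 °C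
Reagents that add atoms: none
Why: Dess–Martin oxidation of the secondary alcohol to the ketone; the tertiary C4 hydroxyl cannot be oxidised and the α-ketol is not cleaved. The transient C3 centre disappears.

Step 23
Reactants: 25 C3 ketone
Product: 26 8,9-cis-epoxide
Conditions: mCPBA, NaHCO3, CH2Cl2, 0 °C
Reagents that add atoms: 3-chloroperbenzoic acid, OOC(=O)c1cccc(Cl)c1
Why: Prilezhaev epoxidation of the only electron-rich alkene; the lactone enoate is inert. With H7 and H10 in the alkene plane (A(1,3) strain of a Z alkene) the ring hangs on one face and the peracid comes from the outer face, which carries C11 and the C10 methyl; this sets C8–O as in the target.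

Step 24
Reactants: 26 8,9-cis-epoxide
Product: 27 CNP0203887.1
Conditions: 3-methylbutanoic acid, chiral Co(salen) [N,N′-bis(3,5-di-tert-butylsalicylidene)-1,2-cyclohexanediamine complex, divalent cobalt, aired with the acid to the trivalent cobalt carboxylate] (5 mol%), i-Pr2NEt, t-BuOMe, 25 °C
Reagents that add atoms: 3-methylbutanoic acid, CC(C)CC(=O)O
Why: Cobalt–salen catalysed addition of a carboxylic acid to an epoxide (Lewis-acid activation with carboxylate delivery, SN2): attack at C9, the carbon remote from the lactone-bearing C7, with inversion gives the 8R,9R hydroxy ester with C8–OH free. The catalyst enantiomer that favours attack at C9 is used.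

## Compound list

1 | (R)-(+)-pulegone, (5R)-5-methyl-2-(propan-2-ylidene)cyclohexan-1-one | C[C@@H]1CCC(=C(C)C)C(=O)C1 | starting material
2 | (5R)-1,5-dimethyl-2-(propan-2-ylidene)cyclohexan-1-ol (C1 epimers) | C[C@@H]1CCC(=C(C)C)C(C)(O)C1 | intermediate
3 | (4R)-2-hydroxy-2,4-dimethylcyclohexan-1-one (C2 epimers) | C[C@@H]1CCC(=O)C(C)(O)C1 | intermediate
4 | chlorosulfite ester of 3, (4R)-2-(chlorosulfinyloxy)-2,4-dimethylcyclohexan-1-one | C[C@@H]1CCC(=O)C(C)(OS(=O)Cl)C1 | intermediate
5 | (R)-2,4-dimethylcyclohex-2-en-1-one | O=C1CC[C@@H](C)C=C1C | intermediate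
6 | 2H-pyran-2-one | O=C1C=CC=CO1 | starting material
7 | rac-2-oxabicyclo[2.2.0]hex-5-en-3-one (cis-fused, both enantiomers) | O=C1O[C@H]2C=C[C@@H]12.O=C1O[C@@H]2C=C[C@H]12 | intermediate
8 | rac-trans-4-(2,2-dimethylpropanoyloxy)cyclobut-2-ene-1-carboxylic acid (both enantiomers) | OC(=O)[C@@H]1C=C[C@H]1OC(=O)C(C)(C)C.OC(=O)[C@H]1C=C[C@@H]1OC(=O)C(C)(C)C | intermediate
9 | (1R,4R)-4-(2,2-dimethylpropanoyloxy)cyclobut-2-ene-1-carboxylic acid | OC(=O)[C@@H]1C=C[C@H]1OC(=O)C(C)(C)C | intermediate
10 | methyl (1R,4R)-4-(2,2-dimethylpropanoyloxy)cyclobut-2-ene-1-carboxylate (C6 pivalate, C7 ester, trans) | COC(=O)[C@@H]1C=C[C@H]1OC(=O)C(C)(C)C | intermediate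
11 | cis-anti-cis tricyclo[4.4.0.0(2,5)]decan-7-one photoadduct: C3 ketone, C4 methyl, exo C6 pivalate, endo C7 CO2CH3, C10 methyl anti to the central ring | O=C1CC[C@@H](C)[C@H]2[C@]1(C)[C@@H]3[C@@H](OC(=O)C(C)(C)C)[C@H](C(=O)OC)[C@H]23 | intermediate
12 | (4E,8Z)-4,10-dimethylcyclodeca-4,8-dien-3-one with C6 pivalate and C7 CO2CH3 (6,7-trans) | C1C(=O)/C(C)=C/[C@@H](OC(=O)C(C)(C)C)[C@H](C(=O)OC)/C=C\[C@H](C)C1 | intermediate
13 | C3 allylic alcohol of 12 (C3 epimers) | C1C(O)/C(C)=C/[C@@H](OC(=O)C(C)(C)C)[C@H](C(=O)OC)/C=C\[C@H](C)C1 | intermediate
14 | C3 tert-butyldimethylsilyl ether of 13 | C1C(O[Si](C)(C)C(C)(C)C)/C(C)=C/[C@@H](OC(=O)C(C)(C)C)[C@H](C(=O)OC)/C=C\[C@H](C)C1 | intermediate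
15 | (4E,8Z)-diene diol: C6 OH, C7 CH2OH, C3 silyl ether | C1C(O[Si](C)(C)C(C)(C)C)/C(C)=C/[C@@H](O)[C@H](CO)/C=C\[C@H](C)C1 | intermediate
16 | 6,11-bis(triethylsilyl) ether of 15 | C1C(O[Si](C)(C)C(C)(C)C)/C(C)=C/[C@@H](O[Si](CC)(CC)CC)[C@H](CO[Si](CC)(CC)CC)/C=C\[C@H](C)C1 | intermediate
17 | C7 aldehyde (C11 = CHO) with C6 OSiEt3 and C3 OSi(t-Bu)Me2 | C1C(O[Si](C)(C)C(C)(C)C)/C(C)=C/[C@@H](O[Si](CC)(CC)CC)[C@H](C=O)/C=C\[C@H](C)C1 | intermediate
18 | C7 ethynyl compound (C11≡C13H) with C6 OSiEt3 | C1C(O[Si](C)(C)C(C)(C)C)/C(C)=C/[C@@H](O[Si](CC)(CC)CC)[C@H](C#C)/C=C\[C@H](C)C1 | intermediate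
19 | C6 alcohol of 18 (allylic to C4=C5, homopropargylic) | C1C(O[Si](C)(C)C(C)(C)C)/C(C)=C/[C@@H](O)[C@H](C#C)/C=C\[C@H](C)C1 | intermediate
20 | 4,5-epoxide of 19, oxygen syn to the C6 hydroxyl (threo), 8Z alkene | C1C(O[Si](C)(C)C(C)(C)C)[C@@]2(C)O[C@@H]2[C@@H](O)[C@H](C#C)/C=C\[C@H](C)C1 | intermediate
21 | (4R,5R)-4,5,6-triol with C3 silyl ether, C7 ethynyl, 8Z alkene | C1C(O[Si](C)(C)C(C)(C)C)[C@](C)(O)[C@H](O)[C@@H](O)[C@H](C#C)/C=C\[C@H](C)C1 | intermediate
22 | trans-fused 6,12-olide with C13 methylene, C4 and C5 hydroxyls, C3 silyl ether, 8Z alkene | C=C1C(=O)O[C@H]2[C@H]1/C=C\[C@H](C)CCC(O[Si](C)(C)C(C)(C)C)[C@](C)(O)[C@@H]2O | intermediate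
23 | C5 isobutyrate of 22 | C=C1C(=O)O[C@H]2[C@H]1/C=C\[C@H](C)CCC(O[Si](C)(C)C(C)(C)C)[C@](C)(O)[C@@H]2OC(=O)C(C)C | intermediate
24 | C3 alcohol (silyl ether of 23 removed) | C=C1C(=O)O[C@H]2[C@H]1/C=C\[C@H](C)CCC(O)[C@](C)(O)[C@@H]2OC(=O)C(C)C | intermediate
25 | C3 ketone: target skeleton with C8=C9 (Z) in place of the C8 hydroxyl and C9 ester | C=C1C(=O)O[C@H]2[C@H]1/C=C\[C@H](C)CCC(=O)[C@](C)(O)[C@@H]2OC(=O)C(C)C | intermediate
26 | 8,9-cis-epoxide of 25, oxygen on the face of C11 and the C10 methyl | C=C1C(=O)O[C@H]2[C@H]1[C@H]3O[C@H]3[C@H](C)CCC(=O)[C@](C)(O)[C@@H]2OC(=O)C(C)C | intermediate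
27 | CNP0203887.1 (4R,5R,6S,7R,8R,9R,10R in the ring numbering used here) | C=C1C(=O)O[C@H]2[C@H]1[C@@H](O)[C@H](OC(=O)CC(C)C)[C@H](C)CCC(=O)[C@](C)(O)[C@@H]2OC(=O)C(C)C | target

## Step count and least certain steps

Total: 24 steps. Longest linear sequence: 21 steps (6 to 27, steps 4–24); the enone branch (steps 1–3) joins at step 8.

**Step 8 (key step).** The most likely failure is poor control of orientation: the enone α-carbon bonds to C8 instead of C5 because the two faces of the cyclobutene differ too little in bulk. Lesser risks are enone dimerisation and electrocyclic opening of 10 if the solution warms.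

Fallback, setting out from 5 and returning at 16:
- Irradiate 5 with dimethyl (1R,2R)-cyclobut-3-ene-1,2-dicarboxylate F1. Its two alkene carbons are exchanged by the twofold axis, so only one constitution of adduct can form: the keto diester F2 (C6 ester exo, C7 ester endo).
- NaBH4 reduces the ketone to the carbinol F3, and t-BuMe2SiOTf gives the silyl ether F4.
- One equivalent of LiOH should cleave the exposed exo ester to the C6 acid F5.
- (COCl)2 followed by (CH3)2CuLi gives the C6 methyl ketone F6.
- Baeyer–Villiger oxidation with mCPBA, in which the secondary cyclobutyl carbon migrates with retention, gives the C6 acetate F7.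
- i-Bu2AlH gives the tricyclic diol F8, Et3SiOTf gives the bis(triethylsilyl) ether F9, and thermal ring expansion of F9 under the conditions of step 9 returns to 16.

**Step 9.** The likely failures are diversion of the 1,4-diyl into scission of C6–C7, or Cope rearrangement of the product. Both lead to a divinylcyclohexanone whose enol ester and acrylate are conjugated. A second risk is formation of the diene with the other pair of alkene geometries.

Fallback, setting out from 11 and returning at 16: the reductions are moved ahead of the ring expansion. NaBH4 converts 11 into the carbinol F10; t-BuMe2SiOTf gives the silyl ether F11; i-Bu2AlH gives the tricyclic diol F8; Et3SiOTf gives the bis(triethylsilyl) ether F9. F9 has no carbonyl group on C7, so neither fragment of a C6–C7 scission is conjugated. Its flow pyrolysis gives 16 directly.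

**Step 24.** The likely failures are opening at C8 instead of C9, a sluggish reaction because the backside of the epoxide faces the ring interior, and transannular attack by the C4 hydroxyl under activation.

Fallback, setting out from 25 and returning at 27:
- OsO4 (catalytic) with N-methylmorpholine N-oxide should add both oxygens to the outer face of C8=C9, the electron-poor methylene lactone reacting more slowly, to give the cis-diol F12.
- SO2Cl2 and Et3N close the cyclic sulfate F13.
- Cesium 3-methylbutanoate in DMF opens the far more electrophilic sulfate at C9 with inversion, without any acid, to the C8 sulfate monoester F14.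
- Dilute H2SO4 in wet THF hydrolyses the sulfate ester to 27.

**Step 5.** The likely failures are a syn SN2′ course that would give the cis acid, attack of the carboxylate at the acyl carbon, and thermal ring opening of the product.

Fallback, setting out from 7 and returning at 8: dry HCl in Et2O at −20 °C opens 7 to the more robust cis-4-chlorocyclobut-2-ene-1-carboxylic acid F15. Displacement of the allylic chloride by cesium pivalate (DMF, 0 °C), an SN2 reaction with inversion, then gives 8.

## Further compounds

F1 | step 8 | dimethyl (1R,2R)-cyclobut-3-ene-1,2-dicarboxylate | COC(=O)[C@@H]1C=C[C@H]1C(=O)OC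
F2 | step 8 | cis-anti-cis tricyclic keto diester (exo C6 CO2CH3, endo C7 CO2CH3) | O=C1CC[C@@H](C)[C@H]2[C@]1(C)[C@@H]3[C@@H](C(=O)OC)[C@H](C(=O)OC)[C@H]23
F3 | step 8 | C3 carbinol of F2 | OC1CC[C@@H](C)[C@H]2[C@]1(C)[C@@H]3[C@@H](C(=O)OC)[C@H](C(=O)OC)[C@H]23
F4 | step 8 | C3 tert-butyldimethylsilyl ether of F3 | CC(C)(C)[Si](C)(C)OC1CC[C@@H](C)[C@H]2[C@]1(C)[C@@H]3[C@@H](C(=O)OC)[C@H](C(=O)OC)[C@H]23
F5 | step 8 | C6 carboxylic acid, C7 methyl ester | CC(C)(C)[Si](C)(C)OC1CC[C@@H](C)[C@H]2[C@]1(C)[C@@H]3[C@@H](C(=O)O)[C@H](C(=O)OC)[C@H]23
F6 | step 8 | C6 methyl ketone, C7 methyl ester | CC(C)(C)[Si](C)(C)OC1CC[C@@H](C)[C@H]2[C@]1(C)[C@@H]3[C@@H](C(C)=O)[C@H](C(=O)OC)[C@H]23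
F7 | step 8 | C6 acetate, C7 methyl ester | CC(C)(C)[Si](C)(C)OC1CC[C@@H](C)[C@H]2[C@]1(C)[C@@H]3[C@@H](OC(C)=O)[C@H](C(=O)OC)[C@H]23
F8 | step 8 | tricyclic diol (C6 OH, C7 CH2OH, C3 silyl ether) | CC(C)(C)[Si](C)(C)OC1CC[C@@H](C)[C@H]2[C@]1(C)[C@@H]3[C@@H](O)[C@H](CO)[C@H]23
F9 | step 8 | tricyclic bis(triethylsilyl) ether of F8 | CC(C)(C)[Si](C)(C)OC1CC[C@@H](C)[C@H]2[C@]1(C)[C@@H]3[C@@H](O[Si](CC)(CC)CC)[C@H](CO[Si](CC)(CC)CC)[C@H]23
F10 | step 9 | C3 carbinol of 11 | OC1CC[C@@H](C)[C@H]2[C@]1(C)[C@@H]3[C@@H](OC(=O)C(C)(C)C)[C@H](C(=O)OC)[C@H]23
F11 | step 9 | C3 tert-butyldimethylsilyl ether of F10 | CC(C)(C)[Si](C)(C)OC1CC[C@@H](C)[C@H]2[C@]1(C)[C@@H]3[C@@H](OC(=O)C(C)(C)C)[C@H](C(=O)OC)[C@H]23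
F12 | step 24 | 8,9-cis-diol (C8 as in the target, C9 epimeric) | C=C1C(=O)O[C@H]2[C@H]1[C@@H](O)[C@@H](O)[C@H](C)CCC(=O)[C@](C)(O)[C@@H]2OC(=O)C(C)C
F13 | step 24 | 8,9-cyclic sulfate of F12 | C=C1C(=O)O[C@H]2[C@H]1[C@H]3OS(=O)(=O)O[C@H]3[C@H](C)CCC(=O)[C@](C)(O)[C@@H]2OC(=O)C(C)C
F14 | step 24 | C8 sulfate monoester (cesium salt) of the C9 isovalerate | C=C1C(=O)O[C@H]2[C@H]1[C@@H](OS(=O)(=O)[O-])[C@H](OC(=O)CC(C)C)[C@H](C)CCC(=O)[C@](C)(O)[C@@H]2OC(=O)C(C)C.[Cs+]
F15 | step 5 | rac-cis-4-chlorocyclobut-2-ene-1-carboxylic acid (both enantiomers) | OC(=O)[C@@H]1C=C[C@@H]1Cl.OC(=O)[C@H]1C=C[C@H]1Cl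
A1 | alternative 1 | (E)-cyclodec-8-en-3-one with C4/C5 acetonide, C6 methoxymethyl ether and C7 isopropenyl group | C1C(=O)[C@]2(C)OC(C)(C)O[C@@H]2[C@@H](OCOC)[C@H](C(C)=C)/C=C/[C@H](C)C1
A2 | alternative 2 | ten-membered (1Z,4E)-dien-3-one with fused 3-methylenetetrahydrofuran, C8 silyl ether and C9 isovalerate | C[C@@H]1/C=C\C(=O)/C(C)=C/[C@H]2OCC(=C)[C@@H]2[C@@H](O[Si](C)(C)C(C)(C)C)[C@@H]1OC(=O)CC(C)C
A3 | alternative 3 | (E)-cyclodec-4-en-9-one with C3 ethylene ketal, fused 3-methylenetetrahydrofuran and C8 silyl ether | O=C1[C@H](C)CCC2(OCCO2)/C(C)=C/[C@H]3OCC(=C)[C@@H]3[C@H]1O[Si](C)(C)C(C)(C)C
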